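## Analysis of the target

Target 41 is a germacranolide: a ten-membered carbocycle (C1–C10) trans-fused across C6–C7 to an α-methylene-γ-butyrolactone (C11=C13 methylene, C12 carbonyl, ring oxygen on C6). The carbocycle holds one endocyclic trisubstituted alkene, C4(CH3)=C5, of Z geometry, a secondary allylic carbinol at C3, an isobutyrate at C8 and a tertiary methyl carbinol at C10; C1, C2 and C9 are methylenes. The five stereocentres are 3S, 6R, 7R, 8R and 10S. C6, C7 and C8 are contiguous: the C6 oxygen and the C7–C11 bond are syn in the aldol sense (H6 and H7 anti, trans-lactone), and the C8 oxygen is 1,3-anti to both the C6 and the C10 oxygen. C3 and C10 are isolated from this triad by the alkene and by methylene groups. The α-methylene lactone is a Michael acceptor and cannot be exposed to carbanions, the C8-acyloxy/C10-hydroxy pair is a masked aldol (retro-aldol and dehydration at the ketone stage, acyl migration later), and the Z alkene is open to isomerisation whenever it is conjugated to a carbonyl group. The synthesis is hard because a ten-membered carbocycle must be closed against entropy and transannular strain, because the quaternary C10 carbinol has no neighbouring stereocentre to control it, and because C8 must be fixed in a flexible ring. The strategy rests on the fact that the oxygenated C8 lies β to the C10 carbinol: the C8–C9 bond can be made with reversed polarity, C8 as an acyl anion (1,3-dithiane) opening a C9–C10 epoxide whose C10 centre, with its methyl group, oxygen and two carbon arms, is that of (S)-linalool 1.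

## Retrosynthetic reasoning

**Lactone and C12.** The O6–C12 bond of 41 is cut to hydroxy acid 40, which is traced through acid 39 and aldehyde 38 to allylic alcohol 37 and its PMB ether 36. An acrylate would not survive the carbanion that closes the ring, so C12 travels as an ether-protected CH2O group and C11=C13 as a plain 1,1-disubstituted alkene. Forward, only C12 may be oxidised (C3 and C6 are still silylated), and desilylation must free the C6 hydroxyl next to the acid so that the five-membered ring closes by itself.

**C8 ester and C8–H.** Ester 36 is cut at the acyl–oxygen bond to diol 35, where a secondary hydroxyl must be acylated beside a tertiary one. Diol 35 comes from β-hydroxy ketone 34 by a reduction in which the C10 hydroxyl carries the hydride, and 34 from dithiane 33 by hydrolysis. The C8 centre is thereby postponed until the ring and C10 exist, and the reduction must give the 1,3-anti (trans) diol.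

**C8–C9, the ring-closing bond.** Macrocycle 33 is cut between C8 and C9 to epoxy dithiane 31. This cut is chosen over others in the ring because the lithiated dithiane intermediate 32 and the epoxide give exactly the β-hydroxy carbonyl pattern C8/C10, and because the ring closure then creates no stereocentre and leaves C3, C6, C7 and C10 as they were set in open-chain compounds. Forward, the carbanion must attack the primary C9 and not the quaternary C10, and it must do so within the molecule.

**Epoxide and C3.** Epoxide 31 is traced through the C9 sulfonate 30 to diol 29 and its acetonide 28. The C3 silyl ether 28 comes from carbinol 27, which is cut at C3–H to enone 26, so that C3 is set by a catalyst-controlled reduction and not by the preceding carbon–carbon bond formation. Enone 26 comes from the epimeric allylic alcohols 25.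

**C3–C4.** Alcohols 25 are cut between C3 and C4 into alkenyl iodide 24 and aldehyde 5. The cut next to the alkene uses the iodide as a configurationally stable Z-alkenyl donor and joins two fragments of similar size. Forward, a chemoselective alkenyl-metal addition to the aldehyde must tolerate the dithiane and the ethers.

**C1–C3, C9, C10.** Aldehyde 5 comes from alcohol 4, the acetonide of triol 3, which is the product of cleaving both alkenes of 1. The vinyl group of 1 becomes C9 and the prenyl chain becomes C1–C3, while the carbinol carbon is never touched.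

**C8 dithiane and C6–C7.** Dithiane 24 comes from aldehyde 22 and dithiol 23. Aldehyde 22 is traced through alcohol 21 and silyl ether 20 to aldol adduct 19, which is cut between C6 and C7 into imide 17 and enal 9. An auxiliary-controlled syn-aldol reaction is the most reliable way to set the C6/C7 pair in absolute terms, and the acyl carbon of the imide is C8, at the oxidation level needed for the dithiane.

**Small fragments.** Enal 9 comes from iodo alcohol 8 and this from alkynol 6, where a hydroxyl-directed trans-hydrometalation fixes the Z geometry. Imide 17 is acid 13 bound to auxiliary 14. Acid 13 comes from allylic chloride 11 by carboxylation, and 11 from dichloride 10.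

## Alternatives that were turned down

**Alternative 1: enone–cyclobutene photocycloaddition, then cycloreversion.** The disconnection cuts C4–C5 and C1–C10 together and traces the skeleton to cyclohexenone A1 (C6 ketone, C5=C10, C7 and C8 substituents in place) and cyclobutene ester A2. In the forward key step, irradiation joins A1 and A2 head-to-head to the cis-anti-cis adduct A3. The bicyclo[2.2.0]hexane unit of A3 would later open thermally to the ten-membered ring.
- For: two ring bonds and the whole ring perimeter are formed in one step, and the medium ring arises by strain release from a rigid tricycle, without high dilution. On the ring-forming event this is stronger than the chosen route.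
- Against: the ring opening necessarily leaves a second ring alkene at C1=C10, which 41 does not have. C10 would then have to be made by a regio- and face-selective hydration in a flexible ring.
- Against: C4 arrives as an ester carbon, C3 is not oxygenated, C6 is a ketone and the lactone lacks its methylene.
- Against: the head-to-head sense and the facial selectivity of the photocycloaddition are not secured by the substituents of A1, and cyclodeca-1,5-dienes are prone to Cope rearrangement at the temperatures of cycloreversion.
- Comparison: the chosen route has no surplus unsaturation to remove, buys C10 from 1 and sets C3 before ring closure, at the price of an entropically harder ring closure.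

**Alternative 2: Nozaki–Hiyama–Kishi closure at C3–C4 on the finished lactone.** The disconnection cuts C3–C4 of the fully functionalised molecule to the iodo aldehyde A4. In the forward key step, CrCl2 with catalytic NiCl2 turns the (Z)-alkenyl iodide of A4 into an alkenylchromium species that adds to the C3 aldehyde and gives A5, the C10 triethylsilyl ether of the target.
- For: the addition is chemoselective for the aldehyde and tolerates lactone and ester. Closures of this kind are better precedented for medium rings than carbanion alkylations, and only one desilylation follows. On precedent and on functional-group tolerance this is stronger than the chosen key step.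
- Against: C3 is created in the ring-closing event with nothing but ring conformation to control it.
- Against: A4 must carry the α-methylene lactone and an enolisable aldehyde through its assembly.
- Against: the C8/C10 pattern with its quaternary carbinol must still be built in an open chain.
- Comparison: the chosen route closes the ring without creating a stereocentre, sets C3 by reagent control and introduces the Michael acceptor last. The Nozaki–Hiyama–Kishi closure is kept as the reserve for the key step.

**Alternative 3: Grob fragmentation of an epoxy alcohol in a lactone-fused cis-decalin.** The disconnection re-forms the C5–C10 bond, so that the ten-membered ring is hidden in a decalin with a C10 alkoxide and a C3–C4 epoxide. In the forward key step, Ti(OiPr)4 triggers the fragmentation: the C10 alkoxide pushes, C5–C10 breaks, C4=C5 and the C10 ketone form and the epoxide opens to the C3 alkoxide, giving A6.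
- For: the ring is formed from a rigid bicycle without high dilution, and the Z geometry and the C3 configuration follow stereospecifically from the antiperiplanar arrangement. On these two points it is stronger than the chosen route.
- Against: A6 has a C10 ketone, so the methyl group and the C10 configuration must be introduced by addition to a ten-membered ketone in the presence of the lactone.
- Against: the lactone lacks its methylene and C8 needs a protecting-group exchange.
- Against: three stereocentres of the decalin (C4, C5, C10) must be set correctly only to be destroyed, and the Lewis acid can divert the epoxy alcohol into simple epoxide opening or 1,2-shift.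
- Comparison: the chosen route sets only stereocentres that survive into 41 and takes C10 from the chiral pool, but accepts a macrocyclisation in place of a fragmentation.

Key step: step 20

## Remarks before the steps

- Assumption: (S)-linalool 1 is used in enantiomerically pure form, since C10 of every later compound derives from it.
- Locants C1–C13 in names of intermediates are those of 41. "Configured as in 41" means the same spatial arrangement of the corresponding substituents (the CIP letter can change with the substituents).
- Abbreviations: TBS = tert-butyldimethylsilyl, PMB = 4-methoxybenzyl, TES = triethylsilyl, TMS = trimethylsilyl, HMPA = hexamethylphosphoramide, DDQ = 2,3-dichloro-5,6-dicyano-1,4-benzoquinone.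

## Steps

Step 1
Reactants: 1 (S)-(+)-linalool
Product: 3 (2S)-2-methylpentane-1,2,5-triol, via bis-ozonide 2 (not isolated)
Conditions: O3, CH2Cl2, −78 °C; then NaBH4, MeOH, −78 °C → rt
Reagents that add atoms: ozone, O=[O+][O-]
Why: Ozonolysis cleaves both alkenes and NaBH4 reduces the ozonides to primary alcohols; the carbinol carbon (future C10) is not involved and keeps its configuration.

Step 2
Reactants: 3 (2S)-2-methylpentane-1,2,5-triol
Product: 4 3-[(4S)-2,2,4-trimethyl-1,3-dioxolan-4-yl]propan-1-ol
Conditions: Me2C(OMe)2, p-toluenesulfonic acid (cat.), acetone, rt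
Reagents that add atoms: 2,2-dimethoxypropane, COC(C)(C)OC
Why: Acid-catalysed acetalisation; the five-membered dioxolane of the vicinal diol forms in preference to a medium-ring acetal, so the C3 hydroxyl stays free.

Step 3
Reactants: 4 3-[(4S)-2,2,4-trimethyl-1,3-dioxolan-4-yl]propan-1-ol
Product: 5 3-[(4S)-2,2,4-trimethyl-1,3-dioxolan-4-yl]propanal
Conditions: 2,2,6,6-tetramethylpiperidin-1-oxyl (cat.), PhI(OAc)2, CH2Cl2, rt
Reagents that add atoms: none
Why: Oxoammonium-mediated oxidation of a primary alcohol stops at the aldehyde and does not harm the acetonide.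

Step 4
Reactants: 6 but-2-yn-1-ol
Product: 8 (2Z)-3-iodobut-2-en-1-ol, via cyclic alkenylalanate 7 (not isolated)
Conditions: NaAlH2(OCH2CH2OMe)2, THF, 0 °C → rt; then I2, −78 °C
Reagents that add atoms: iodine, II
Why: Hydroxyl-directed trans-hydroalumination places aluminium on the distal alkyne carbon, cis to the CH2O group in a five-membered alanate; iodinolysis with retention gives the Z iodide, which is the C4=C5 geometry of 41.

Step 5
Reactants: 8 (2Z)-3-iodobut-2-en-1-ol
Product: 9 (2Z)-3-iodobut-2-enal
Conditions: MnO2, CH2Cl2, rt, dark; used at once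
Reagents that add atoms: none
Why: MnO2 oxidises the allylic alcohol under neutral conditions, which preserves the Z geometry of the β-iodo enal.

Step 6
Reactants: 10 3-chloro-2-(chloromethyl)prop-1-ene
Product: 11 1-({[2-(chloromethyl)prop-2-en-1-yl]oxy}methyl)-4-methoxybenzene
Conditions: 4-MeOC6H4CH2OH, NaH, THF/DMF, 0 °C; then 10 (3 equiv), Bu4NI (cat.), rt
Reagents that add atoms: 4-methoxybenzyl alcohol, COc1ccc(CO)cc1
Why: Williamson etherification at one of two equivalent allylic chlorides; the excess of 10 suppresses the second substitution.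

Step 7
Reactants: 11 1-({[2-(chloromethyl)prop-2-en-1-yl]oxy}methyl)-4-methoxybenzene
Product: 13 3-{[(4-methoxybenzyl)oxy]methyl}but-3-enoic acid, via allylmagnesium chloride 12 (not isolated)
Conditions: Mg, THF, 0 °C (slow addition); then CO2, −78 °C; cold 1 M HCl
Reagents that add atoms: carbon dioxide, O=C=O
Why: Formation and carboxylation of an allylic Grignard reagent; the 2-substituted allyl unit has two equivalent termini, so a single β,γ-unsaturated acid results.

Step 8
Reactants: 13 3-{[(4-methoxybenzyl)oxy]methyl}but-3-enoic acid; 14 (4S)-4-benzyl-1,3-oxazolidin-2-one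
Product: 17 (4S)-4-benzyl-3-(3-{[(4-methoxybenzyl)oxy]methyl}but-3-enoyl)-1,3-oxazolidin-2-one, via mixed pivalic anhydride 15 (not isolated), via N-lithio oxazolidinone 16 (not isolated)
Conditions: t-BuCOCl, Et3N, THF, −78 → 0 °C; then 16 (from 14, n-BuLi, THF, −78 °C), −78 → 0 °C
Reagents that add atoms: none
Why: N-Acylation of the lithiated auxiliary by the mixed anhydride at low temperature, where the β,γ-alkene does not move into conjugation.

Step 9
Reactants: 17 (4S)-4-benzyl-3-(3-{[(4-methoxybenzyl)oxy]methyl}but-3-enoyl)-1,3-oxazolidin-2-one; 9 (2Z)-3-iodobut-2-enal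
Product: 19 (4S)-4-benzyl-3-[(2S,3S,4Z)-3-hydroxy-5-iodo-2-{3-[(4-methoxybenzyl)oxy]prop-1-en-2-yl}hex-4-enoyl]-1,3-oxazolidin-2-one, via Z boron enolate 18 (not isolated)
Conditions: Bu2BOTf (1.2 equiv), i-Pr2NEt (1.1 equiv), CH2Cl2, −78 → 0 °C; 9, −78 → −20 °C; then pH 7 buffer, MeOH, H2O2, 0 °C
Reagents that add atoms: none
Why: Evans syn-aldol reaction: the Z boron enolate reacts at its α-carbon through a Zimmerman–Traxler chair on the face opposite the benzyl group, which sets C7 and C6 (6,7-syn) in the absolute sense of 41; keeping the amine below the boron triflate leaves no free base to attack the β-iodo enal.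

Step 10
Reactants: 19 aldol adduct
Product: 20 C6 TBS ether of 19
Conditions: TBSOTf, 2,6-lutidine, CH2Cl2, −78 → 0 °C
Reagents that add atoms: tert-butyldimethylsilyl trifluoromethanesulfonate, CC(C)(C)[Si](C)(C)OS(=O)(=O)C(F)(F)F
Why: Silyl triflate silylation of a hindered secondary hydroxyl; this also blocks retro-aldol cleavage in the following steps.

Step 11
Reactants: 20 C6 TBS ether of 19
Product: 21 (2R,3S,4Z)-3-[(tert-butyldimethylsilyl)oxy]-5-iodo-2-{3-[(4-methoxybenzyl)oxy]prop-1-en-2-yl}hex-4-en-1-ol
Conditions: LiBH4, MeOH (1 equiv), Et2O, 0 °C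
Reagents that add atoms: none
Why: Reductive removal of the auxiliary by hydride attack at the exocyclic carbonyl; the conditions are not basic enough to epimerise C7, and the alkenyl iodide and the ethers are inert.

Step 12
Reactants: 21 primary alcohol (C8–OH)
Product: 22 (2S,3S,4Z)-3-[(tert-butyldimethylsilyl)oxy]-5-iodo-2-{3-[(4-methoxybenzyl)oxy]prop-1-en-2-yl}hex-4-enal
Conditions: 2,2,6,6-tetramethylpiperidin-1-oxyl (cat.), PhI(OAc)2, CH2Cl2, 0 °C → rt; used at once
Reagents that add atoms: none
Why: Base-free oxoammonium oxidation, chosen because the aldehyde is α-branched and β,γ-unsaturated and would epimerise or conjugate under basic conditions.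

Step 13
Reactants: 22 C8 aldehyde; 23 propane-1,3-dithiol
Product: 24 2-substituted 1,3-dithiane (C8) carrying C7H[C(=CH2)CH2OPMB]–C6H(OTBS)–C5H=C4(CH3)I (4Z; C6, C7 configured as in 41)
Conditions: BF3·OEt2 (0.3 equiv), CH2Cl2, −78 → −40 °C
Reagents that add atoms: none
Why: Lewis-acid-catalysed dithioacetalisation of an aldehyde is fast at low temperature, where the TBS and PMB ethers are retained and the α-centre has no time to enolise.

Step 14
Reactants: 24 dithiane alkenyl iodide; 5 3-[(4S)-2,2,4-trimethyl-1,3-dioxolan-4-yl]propanal
Product: 25 allylic alcohols from C3–C4 coupling (both C3 epimers; acetonide at C9/C10)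
Conditions: CrCl2 (5 equiv), NiCl2 (2 mol %), DMSO, rt
Reagents that add atoms: none
Why: Nozaki–Hiyama–Kishi reaction: zerovalent nickel inserts into the alkenyl iodide, the alkenyl group passes to chromium and adds to the aldehyde with retention of the Z geometry; the dithiane, the ethers and the acetonide are tolerated, and both C3 epimers are carried on.

Step 15
Reactants: 25 allylic alcohols (C3 epimers)
Product: 26 (4Z)-enone (C3 ketone)
Conditions: SO3·pyridine, DMSO, i-Pr2NEt, CH2Cl2, 0 °C
Reagents that add atoms: none
Why: Parikh–Doering oxidation with activated DMSO does not oxidise the dithiane sulfur atoms and converges the two epimers to one enone.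

Step 16
Reactants: 26 (4Z)-enone
Product: 27 (3S)-allylic alcohol
Conditions: (R)-1-methyl-3,3-diphenyltetrahydro-1H,3H-pyrrolo[1,2-c][1,3,2]oxazaborole (0.3 equiv), catecholborane, toluene, −78 °C
Reagents that add atoms: none
Why: CBS reduction: the ketone binds to the oxazaborolidine with the alkenyl group as the large substituent, and the (R)-catalyst delivers hydride to the face that gives the 3S carbinol (reagent control); catecholborane at low temperature leaves the 1,1-disubstituted alkene alone.

Step 17
Reactants: 27 (3S)-allylic alcohol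
Product: 28 C3, C6 bis-TBS ether (acetonide at C9/C10)
Conditions: TBSOTf, 2,6-lutidine, CH2Cl2, −78 °C
Reagents that add atoms: tert-butyldimethylsilyl trifluoromethanesulfonate, CC(C)(C)[Si](C)(C)OS(=O)(=O)C(F)(F)F
Why: Silylation of the secondary allylic hydroxyl; at −78 °C the acetonide is not opened by the silyl triflate.

Step 18
Reactants: 28 bis-TBS acetonide
Product: 29 C9, C10 diol
Conditions: pyridinium p-toluenesulfonate (0.2 equiv), MeOH, rt
Reagents that add atoms: none
Why: Mild acid-catalysed transacetalisation with methanol removes the terminal acetonide, while secondary TBS ethers, the PMB ether and the dithiane are stable to this acid at room temperature.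

Step 19
Reactants: 29 C9, C10 diol
Product: 31 epoxy dithiane (key precursor; (2S)-2-methyloxiran-2-yl group from C9/C10), via C9 tosylate 30 (not isolated)
Conditions: NaH (2.2 equiv), 1-(p-toluenesulfonyl)imidazole, THF, 0 °C → rt
Reagents that add atoms: none
Why: One-pot epoxide formation: the primary alkoxide is sulfonylated selectively and the tertiary alkoxide displaces the sulfonate (3-exo-tet); no bond to C10 is broken, so its configuration is retained, and NaH does not deprotonate the dithiane.

Step 20
Reactants: 31 epoxy dithiane
Product: 33 ten-membered carbocycle (C8 spiro-1,3-dithiane, free C10 tertiary alcohol, C3 and C6 TBS ethers, C12 PMB ether), via 2-lithio-1,3-dithiane 32 (not isolated)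
Conditions: t-BuLi (1.1 equiv), THF/HMPA (10:1), 0.002 M, −78 °C, 10 min; then −78 → 0 °C; aq. NH4Cl
Reagents that add atoms: none
Why: Proposed new method: t-BuLi in THF–HMPA removes the C8–H of the 2-alkyl-1,3-dithiane within minutes at −78 °C to give the acyl-anion equivalent 32, which on warming attacks the primary epoxide carbon C9 from the rear (SN2), forming C8–C9 and releasing the C10 lithium alkoxide. The closest known reaction types are the intermolecular opening of terminal and 2,2-disubstituted epoxides by 2-lithio-1,3-dithianes and the intramolecular alkylation of sulfur- or cyano-stabilised carbanions that closes ten-membered carbocycles; their combination in one ring closure is the extension proposed here. The ten-membered ring closes in the endo mode with respect to the epoxide (attack on the distal carbon, so that C9 and C10 both become ring members); the 9-exo alternative would require substitution at the fully substituted C10 and is sterically excluded, which also leaves the linalool-derived C10 configuration untouched. No stereocentre is created, because C8 becomes a spiro carbon with two equivalent sulfur substituents. The step needs ring closure to outrun oligomerisation, for which high dilution and the restriction of the nine-atom tether by the Z alkene and the C6/C7 substituents are relied on. It also needs the charge to stay on C8: in THF–HMPA the equilibrium of the 1,4-silyl shift between the C6 oxygen and C8 lies on the side of the sulfur-stabilised carbanion, and the dithiane C–H is kinetically far more acidic than the allylic and benzylic ether positions.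

Step 21
Reactants: 33 ten-membered dithiane
Product: 34 β-hydroxy ketone (C8 ketone, C10–OH)
Conditions: MeI, CaCO3, MeCN/H2O (9:1), 45 °C
Reagents that add atoms: water, O
Why: Alkylative dithiane hydrolysis: S-methylation turns sulfur into a leaving group and water captures the thionium ion; the buffered, non-oxidising conditions are chosen to spare the two alkenes, the PMB ether and the base-sensitive β-hydroxy ketone.

Step 22
Reactants: 34 β-hydroxy ketone
Product: 35 8,10-anti diol (new C8 carbinol configured as in 41)
Conditions: Me4NBH(OAc)3, MeCN/AcOH (1:1), −30 °C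
Reagents that add atoms: none
Why: Evans–Saksena reduction: the C10 hydroxyl exchanges onto boron and the hydride is delivered to C8 within the molecule through a six-membered transition state, while free triacetoxyborohydride does not reduce the ketone. The 1,3-anti (trans) diol of 41 is the normal outcome of this delivery and in the ring requires the chair in which the ring bonds at C8 and C10 are cis to each other.

Step 23
Reactants: 35 8,10-anti diol
Product: 36 C8 isobutyrate
Conditions: (i-PrCO)2O, Et3N, 4-(dimethylamino)pyridine (cat.), CH2Cl2, 0 °C → rt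
Reagents that add atoms: isobutyric anhydride, CC(C)C(=O)OC(=O)C(C)C
Why: Nucleophile-catalysed acylation distinguishes the secondary C8 hydroxyl from the tertiary C10 hydroxyl, which does not react under these conditions.

Step 24
Reactants: 36 C8 isobutyrate
Product: 37 C12 allylic alcohol
Conditions: DDQ, CH2Cl2/pH 7 buffer (10:1), 0 °C
Reagents that add atoms: none
Why: Oxidative cleavage of the PMB ether by benzylic hydride abstraction and hydrolysis of the oxocarbenium ion; silyl ethers, ester and tertiary alcohol are inert.

Step 25
Reactants: 37 C12 allylic alcohol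
Product: 38 C12 aldehyde (2-substituted acrolein)
Conditions: MnO2, CH2Cl2, rt
Reagents that add atoms: none
Why: MnO2 oxidises only the primary allylic alcohol; C3 and C6 are silylated and the tertiary alcohol cannot be oxidised.

Step 26
Reactants: 38 C12 aldehyde
Product: 39 C12 acrylic acid
Conditions: NaClO2, NaH2PO4, 2-methylbut-2-ene, t-BuOH/H2O, 0 °C → rt
Reagents that add atoms: sodium chlorite, [Na+].[O-]Cl=O
Why: Pinnick oxidation converts the enal into the acrylic acid without touching the alkenes, since the scavenger removes the hypochlorous acid formed.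

Step 27
Reactants: 39 C12 acrylic acid
Product: 41 CNP0163972.1 (target), via dihydroxy acid 40 (not isolated)
Conditions: HF·pyridine, THF, 0 °C → rt
Reagents that add atoms: none
Why: Fluoride cleaves both TBS ethers, and the freed C6 hydroxyl closes the five-membered ring with the C12 acid under the mildly acidic conditions; C6 and C7 are already trans-disposed, so the trans-fused α-methylene lactone forms without any change at a stereocentre.

## Compound list

1 | (S)-(+)-linalool, (3S)-3,7-dimethylocta-1,6-dien-3-ol | C=C[C@@](C)(O)CCC=C(C)C | starting material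
2 | bis-ozonide of 1 (both alkenes as 1,2,4-trioxolanes, carbinol centre unchanged) | O1COOC1[C@@](C)(O)CCC1OOC(C)(C)O1 | intermediate
3 | (2S)-2-methylpentane-1,2,5-triol | OC[C@@](C)(O)CCCO | intermediate
4 | 3-[(4S)-2,2,4-trimethyl-1,3-dioxolan-4-yl]propan-1-ol | OCCC[C@@]1(C)COC(C)(C)O1 | intermediate
5 | 3-[(4S)-2,2,4-trimethyl-1,3-dioxolan-4-yl]propanal | O=CCC[C@@]1(C)COC(C)(C)O1 | intermediate
6 | but-2-yn-1-ol | CC#CCO | starting material
7 | sodium cyclic (Z)-alkenylalanate from 6 (five-membered C=C–C–O–Al ring, two 2-methoxyethoxy ligands) | [Na+].CC1=CCO[Al-]1(OCCOC)OCCOC | intermediate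
8 | (2Z)-3-iodobut-2-en-1-ol | C/C(I)=C/CO | intermediate
9 | (2Z)-3-iodobut-2-enal | C/C(I)=C/C=O | intermediate
10 | 3-chloro-2-(chloromethyl)prop-1-ene | C=C(CCl)CCl | starting material
11 | 1-({[2-(chloromethyl)prop-2-en-1-yl]oxy}methyl)-4-methoxybenzene | C=C(CCl)COCc1ccc(OC)cc1 | intermediate
12 | (2-{[(4-methoxybenzyl)oxy]methyl}prop-2-en-1-yl)magnesium chloride | C=C(C[Mg]Cl)COCc1ccc(OC)cc1 | intermediate
13 | 3-{[(4-methoxybenzyl)oxy]methyl}but-3-enoic acid | C=C(CC(=O)O)COCc1ccc(OC)cc1 | intermediate
14 | (4S)-4-benzyl-1,3-oxazolidin-2-one | O=C1N[C@@H](Cc2ccccc2)CO1 | starting material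
15 | mixed anhydride of 13 with pivalic acid | C=C(CC(=O)OC(=O)C(C)(C)C)COCc1ccc(OC)cc1 | intermediate
16 | N-lithio derivative of 14 | [Li]N1[C@@H](Cc2ccccc2)COC1=O | intermediate
17 | (4S)-4-benzyl-3-(3-{[(4-methoxybenzyl)oxy]methyl}but-3-enoyl)-1,3-oxazolidin-2-one | O=C1OC[C@H](Cc2ccccc2)N1C(=O)CC(=C)COCc1ccc(OC)cc1 | intermediate
18 | (Z)-di-n-butylboron enolate of 17 | CCCCB(CCCC)O/C(=C\C(=C)COCc1ccc(OC)cc1)N1C(=O)OC[C@@H]1Cc1ccccc1 | intermediate
19 | syn-aldol adduct, (4S)-4-benzyl-3-[(2S,3S,4Z)-3-hydroxy-5-iodo-2-{3-[(4-methoxybenzyl)oxy]prop-1-en-2-yl}hex-4-enoyl]-1,3-oxazolidin-2-one | O=C1OC[C@H](Cc2ccccc2)N1C(=O)[C@@H](C(=C)COCc1ccc(OC)cc1)[C@H](O)/C=C(/C)I | intermediate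
20 | C6 TBS ether of 19 | O=C1OC[C@H](Cc2ccccc2)N1C(=O)[C@@H](C(=C)COCc1ccc(OC)cc1)[C@H](O[Si](C)(C)C(C)(C)C)/C=C(/C)I | intermediate
21 | (2R,3S,4Z)-3-[(tert-butyldimethylsilyl)oxy]-5-iodo-2-{3-[(4-methoxybenzyl)oxy]prop-1-en-2-yl}hex-4-en-1-ol | OC[C@@H](C(=C)COCc1ccc(OC)cc1)[C@H](O[Si](C)(C)C(C)(C)C)/C=C(/C)I | intermediate
22 | (2S,3S,4Z)-3-[(tert-butyldimethylsilyl)oxy]-5-iodo-2-{3-[(4-methoxybenzyl)oxy]prop-1-en-2-yl}hex-4-enal | O=C[C@@H](C(=C)COCc1ccc(OC)cc1)[C@H](O[Si](C)(C)C(C)(C)C)/C=C(/C)I | intermediate
23 | propane-1,3-dithiol | SCCCS | starting material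
24 | 1,3-dithiane of 22 (C8 dithiane; C7 with 3-(PMB-oxy)prop-1-en-2-yl; C6 OTBS; (4Z)-C4 iodide; C6, C7 configured as in 41) | S1CCCSC1[C@@H](C(=C)COCc2ccc(OC)cc2)[C@H](O[Si](C)(C)C(C)(C)C)/C=C(/C)I | intermediate
25 | C3 allylic alcohols from 24 and 5 (both C3 epimers; C9/C10 acetonide) | S1CCCSC1[C@@H](C(=C)COCc2ccc(OC)cc2)[C@H](O[Si](C)(C)C(C)(C)C)/C=C(/C)C(O)CC[C@@]3(C)COC(C)(C)O3 | intermediate
26 | (4Z)-enone (C3 ketone) | S1CCCSC1[C@@H](C(=C)COCc2ccc(OC)cc2)[C@H](O[Si](C)(C)C(C)(C)C)/C=C(/C)C(=O)CC[C@@]3(C)COC(C)(C)O3 | intermediate
27 | (3S)-allylic alcohol | S1CCCSC1[C@@H](C(=C)COCc2ccc(OC)cc2)[C@H](O[Si](C)(C)C(C)(C)C)/C=C(/C)[C@@H](O)CC[C@@]3(C)COC(C)(C)O3 | intermediate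
28 | C3, C6 bis-TBS ether with C9/C10 acetonide | S1CCCSC1[C@@H](C(=C)COCc2ccc(OC)cc2)[C@H](O[Si](C)(C)C(C)(C)C)/C=C(/C)[C@@H](O[Si](C)(C)C(C)(C)C)CC[C@@]3(C)COC(C)(C)O3 | intermediate
29 | C9, C10 diol (C3, C6 bis-TBS ether) | S1CCCSC1[C@@H](C(=C)COCc2ccc(OC)cc2)[C@H](O[Si](C)(C)C(C)(C)C)/C=C(/C)[C@@H](O[Si](C)(C)C(C)(C)C)CC[C@](C)(O)CO | intermediate
30 | C9 p-toluenesulfonate of 29 (C10–OH free) | S1CCCSC1[C@@H](C(=C)COCc2ccc(OC)cc2)[C@H](O[Si](C)(C)C(C)(C)C)/C=C(/C)[C@@H](O[Si](C)(C)C(C)(C)C)CC[C@](C)(O)COS(=O)(=O)c3ccc(C)cc3 | intermediate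
31 | epoxy dithiane, key precursor (C8 dithiane, C9–C10 (2S)-2-methyloxirane, C3 and C6 OTBS, C12 OPMB; C3, C6, C7 configured as in 41) | S1CCCSC1[C@@H](C(=C)COCc2ccc(OC)cc2)[C@H](O[Si](C)(C)C(C)(C)C)/C=C(/C)[C@@H](O[Si](C)(C)C(C)(C)C)CC[C@@]3(C)CO3 | intermediate
32 | 2-lithio-1,3-dithiane derived from 31 | [Li]C1(SCCCS1)[C@@H](C(=C)COCc2ccc(OC)cc2)[C@H](O[Si](C)(C)C(C)(C)C)/C=C(/C)[C@@H](O[Si](C)(C)C(C)(C)C)CC[C@@]3(C)CO3 | intermediate
33 | ten-membered key product ((4Z)-cyclodecene; C8 spiro-1,3-dithiane; C10 methyl carbinol; C3 and C6 OTBS; C7 3-(PMB-oxy)prop-1-en-2-yl; C3, C6, C7, C10 configured as in 41) | CC(C)(C)[Si](C)(C)O[C@@H]1/C=C(/C)[C@@H](O[Si](C)(C)C(C)(C)C)CC[C@](C)(O)CC2(SCCCS2)[C@H]1C(=C)COCc1ccc(OC)cc1 | intermediate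
34 | C8 ketone (β-hydroxy ketone) | CC(C)(C)[Si](C)(C)O[C@@H]1/C=C(/C)[C@@H](O[Si](C)(C)C(C)(C)C)CC[C@](C)(O)CC(=O)[C@H]1C(=C)COCc1ccc(OC)cc1 | intermediate
35 | 8,10-anti diol (C8 configured as in 41) | CC(C)(C)[Si](C)(C)O[C@@H]1/C=C(/C)[C@@H](O[Si](C)(C)C(C)(C)C)CC[C@](C)(O)C[C@@H](O)[C@H]1C(=C)COCc1ccc(OC)cc1 | intermediate
36 | C8 isobutyrate | CC(C)(C)[Si](C)(C)O[C@@H]1/C=C(/C)[C@@H](O[Si](C)(C)C(C)(C)C)CC[C@](C)(O)C[C@@H](OC(=O)C(C)C)[C@H]1C(=C)COCc1ccc(OC)cc1 | intermediate
37 | C12 allylic alcohol | CC(C)(C)[Si](C)(C)O[C@@H]1/C=C(/C)[C@@H](O[Si](C)(C)C(C)(C)C)CC[C@](C)(O)C[C@@H](OC(=O)C(C)C)[C@H]1C(=C)CO | intermediate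
38 | C12 aldehyde | CC(C)(C)[Si](C)(C)O[C@@H]1/C=C(/C)[C@@H](O[Si](C)(C)C(C)(C)C)CC[C@](C)(O)C[C@@H](OC(=O)C(C)C)[C@H]1C(=C)C=O | intermediate
39 | C12 acrylic acid | CC(C)(C)[Si](C)(C)O[C@@H]1/C=C(/C)[C@@H](O[Si](C)(C)C(C)(C)C)CC[C@](C)(O)C[C@@H](OC(=O)C(C)C)[C@H]1C(=C)C(=O)O | intermediate
40 | 3,6,10-trihydroxy acid (seco acid of 41) | O[C@@H]1/C=C(/C)[C@@H](O)CC[C@](C)(O)C[C@@H](OC(=O)C(C)C)[C@H]1C(=C)C(=O)O | intermediate
41 | CNP0163972.1 | C=C1C(=O)O[C@@H]2/C=C(/C)[C@@H](O)CC[C@](C)(O)C[C@@H](OC(=O)C(C)C)[C@@H]12 | target

## Step count and risks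

Total: 27 steps. Longest linear sequence: 22 steps (10 → 41, steps 6–27).

**Step 20 (key step, proposed new method).**
- What may go wrong: the ring closure is too slow. A hindered tertiary carbanion has to reach a neopentyl-type epoxide carbon through a strained ten-membered transition state, so oligomerisation by intermolecular epoxide opening, proton return to C8 on warming, or silyl migration from the C6 oxygen to C8 may win.
- Fallback (known reactions only): form C8–C9 between two molecules and close the ring at C3–C4 by an intramolecular Nozaki–Hiyama–Kishi reaction. It sets out from 24 and 1 and returns at 33.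
- Dithiane 24 is converted by iodine–lithium exchange (t-BuLi, Et2O, −78 °C) and Bu3SnCl into the (Z)-alkenylstannane F1, which masks the iodide against the base.
- In parallel, 1 is ozonised at the trisubstituted alkene only (1 equiv O3, then NaBH4) to (4S)-4-methylhex-5-ene-1,4-diol F2 and silylated at the primary hydroxyl (Et3SiCl, imidazole) to the TES ether F3. Ozonolysis of the vinyl group with NaBH4 work-up gives the diol F4, which is closed (NaH, 1-(p-toluenesulfonyl)imidazole) to the epoxide F5.
- Lithiation of F1 (t-BuLi, THF/HMPA, −78 °C), addition of F5 and trapping of the alkoxide with Me3SiCl give the open-chain adduct F6. I2 replaces tin by iodine with retention (alkenyl iodide F7), and Swern oxidation converts the primary TES ether directly into the aldehyde F8.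
- CrCl2 with catalytic NiCl2 in DMSO at high dilution closes the ring to the allylic alcohols F9. SO3·pyridine/DMSO gives the enone F10, reduction with the oxazaborolidine of step 16 and catecholborane gives the (3S)-alcohol F11, and TBSOTf gives the silyl ether F12. Its tertiary TMS ether is cleaved with K2CO3 in MeOH to give 33.

**Step 22.**
- What may go wrong: poor or reversed facial selectivity. The carbinol is tertiary, so the chair that leads to the anti diol is not clearly preferred, and the ten-membered ring may impose the arrangement in which the ring bonds at C8 and C10 are trans on the transition-state ring, which leads to the 8-epimer.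
- Fallback: from 34, reduce under chelation control with external hydride (Et2BOMe, NaBH4, THF/MeOH, −78 °C) to the 8,10-syn diol F17 and install the ester with inversion by a Mitsunobu reaction (PPh3, diisopropyl azodicarboxylate, isobutyric acid), which returns to the route at 36.

**Step 14.**
- What may go wrong: slow or incomplete coupling. Insertion of zerovalent nickel into the hindered trisubstituted alkenyl iodide may be retarded by coordination of the dithiane sulfur atoms, and the alkenylchromium species may be protonated before it adds.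
- Fallback: replace the carbonyl addition by an acylation. From 5, NaClO2 oxidation gives the acid F13 and coupling with N,O-dimethylhydroxylamine gives the Weinreb amide F14. Iodine–lithium exchange on 24 (t-BuLi, Et2O, −78 °C) and addition to F14 return to the route at enone 26, which also saves step 15.

**Step 21.**
- What may go wrong: slow S-alkylation at the hindered spiro centre, and under prolonged heating retro-aldol ring opening or dehydration of the β-hydroxy ketone and epimerisation at the doubly activated C7.
- Fallback: mask the hydroxyl first. From 33, Et3SiOTf and 2,6-lutidine give the C10 TES ether F15, hydrolysis of its dithiane (MeI, CaCO3) gives the silylated ketone F16, which cannot undergo retro-aldol cleavage, and buffered HF·pyridine at 0 °C removes the tertiary TES group to return at 34 just before the reduction.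

## Further compounds

F1 | step 20 | (Z)-alkenyltributylstannane corresponding to 24 (SnBu3 in place of iodine) | S1CCCSC1[C@@H](C(=C)COCc2ccc(OC)cc2)[C@H](O[Si](C)(C)C(C)(C)C)/C=C(/C)[Sn](CCCC)(CCCC)CCCC
F2 | step 20 | (4S)-4-methylhex-5-ene-1,4-diol | C=C[C@@](C)(O)CCCO
F3 | step 20 | (3S)-3-methyl-6-[(triethylsilyl)oxy]hex-1-en-3-ol | C=C[C@@](C)(O)CCCO[Si](CC)(CC)CC
F4 | step 20 | (2S)-2-methyl-5-[(triethylsilyl)oxy]pentane-1,2-diol | OC[C@@](C)(O)CCCO[Si](CC)(CC)CC
F5 | step 20 | triethyl{3-[(2S)-2-methyloxiran-2-yl]propoxy}silane | CC[Si](CC)(CC)OCCC[C@@]1(C)CO1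
F6 | step 20 | open-chain adduct of F1 and F5 (C8 dithiane, C10 OTMS, C3 OTES, alkenylstannane) | CC[Si](CC)(CC)OCCC[C@](C)(O[Si](C)(C)C)CC1(SCCCS1)[C@@H](C(=C)COCc1ccc(OC)cc1)[C@H](O[Si](C)(C)C(C)(C)C)/C=C(/C)[Sn](CCCC)(CCCC)CCCC
F7 | step 20 | (Z)-alkenyl iodide from F6 | CC[Si](CC)(CC)OCCC[C@](C)(O[Si](C)(C)C)CC1(SCCCS1)[C@@H](C(=C)COCc1ccc(OC)cc1)[C@H](O[Si](C)(C)C(C)(C)C)/C=C(/C)I
F8 | step 20 | C3 aldehyde from F7 | O=CCC[C@](C)(O[Si](C)(C)C)CC1(SCCCS1)[C@@H](C(=C)COCc1ccc(OC)cc1)[C@H](O[Si](C)(C)C(C)(C)C)/C=C(/C)I
F9 | step 20 | ten-membered allylic alcohols (both C3 epimers; C10 OTMS) | CC(C)(C)[Si](C)(C)O[C@@H]1/C=C(/C)C(O)CC[C@](C)(O[Si](C)(C)C)CC2(SCCCS2)[C@H]1C(=C)COCc1ccc(OC)cc1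
F10 | step 20 | ten-membered (4Z)-enone (C10 OTMS) | CC(C)(C)[Si](C)(C)O[C@@H]1/C=C(/C)C(=O)CC[C@](C)(O[Si](C)(C)C)CC2(SCCCS2)[C@H]1C(=C)COCc1ccc(OC)cc1
F11 | step 20 | ten-membered (3S)-alcohol (C10 OTMS) | CC(C)(C)[Si](C)(C)O[C@@H]1/C=C(/C)[C@@H](O)CC[C@](C)(O[Si](C)(C)C)CC2(SCCCS2)[C@H]1C(=C)COCc1ccc(OC)cc1
F12 | step 20 | C10 TMS ether of 33 | CC(C)(C)[Si](C)(C)O[C@@H]1/C=C(/C)[C@@H](O[Si](C)(C)C(C)(C)C)CC[C@](C)(O[Si](C)(C)C)CC2(SCCCS2)[C@H]1C(=C)COCc1ccc(OC)cc1
F13 | step 14 | 3-[(4S)-2,2,4-trimethyl-1,3-dioxolan-4-yl]propanoic acid | OC(=O)CC[C@@]1(C)COC(C)(C)O1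
F14 | step 14 | N-methoxy-N-methyl-3-[(4S)-2,2,4-trimethyl-1,3-dioxolan-4-yl]propanamide | CON(C)C(=O)CC[C@@]1(C)COC(C)(C)O1
F15 | step 21 | C10 TES ether of 33 | CC(C)(C)[Si](C)(C)O[C@@H]1/C=C(/C)[C@@H](O[Si](C)(C)C(C)(C)C)CC[C@](C)(O[Si](CC)(CC)CC)CC2(SCCCS2)[C@H]1C(=C)COCc1ccc(OC)cc1
F16 | step 21 | C10 TES ether of ketone 34 | CC(C)(C)[Si](C)(C)O[C@@H]1/C=C(/C)[C@@H](O[Si](C)(C)C(C)(C)C)CC[C@](C)(O[Si](CC)(CC)CC)CC(=O)[C@H]1C(=C)COCc1ccc(OC)cc1
F17 | step 22 | 8,10-syn diol (C8 epimer of 35) | CC(C)(C)[Si](C)(C)O[C@@H]1/C=C(/C)[C@@H](O[Si](C)(C)C(C)(C)C)CC[C@](C)(O)C[C@H](O)[C@H]1C(=C)COCc1ccc(OC)cc1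
A1 | alternative 1 | cyclohexenone photo-partner (C6 ketone, C5=C10, C8 OTBS, C7 CH2CO2Me) | O=C1C=C(C)C[C@@H](O[Si](C)(C)C(C)(C)C)[C@H]1CC(=O)OC
A2 | alternative 1 | methyl cyclobut-1-ene-1-carboxylate | COC(=O)C1=CCC1
A3 | alternative 1 | cis-anti-cis tricyclic photoadduct containing the bicyclo[2.2.0]hexane | O=C1[C@H](CC(=O)OC)[C@H](O[Si](C)(C)C(C)(C)C)C[C@]2(C)[C@H]1[C@@]3(C(=O)OC)CC[C@@H]23
A4 | alternative 2 | seco iodo aldehyde (finished lactone, C8 isobutyrate, C10 OTES, (Z)-C4 iodide, C3 aldehyde) | C=C1C(=O)O[C@H](/C=C(/C)I)[C@H]1[C@H](OC(=O)C(C)C)C[C@@](C)(O[Si](CC)(CC)CC)CCC=O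
A5 | alternative 2 | C10 triethylsilyl ether of the target | C=C1C(=O)O[C@@H]2/C=C(/C)[C@@H](O)CC[C@](C)(O[Si](CC)(CC)CC)C[C@@H](OC(=O)C(C)C)[C@@H]12
A6 | alternative 3 | ten-membered (4Z)-3-hydroxy-10-keto lactone, C8 TBS ether | C1C(=O)O[C@@H]2/C=C(/C)[C@@H](O)CCC(=O)C[C@@H](O[Si](C)(C)C(C)(C)C)[C@@H]12
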